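The readings come from a simulation from invented constants; scatter was added.

The readings have gone flat. In this stirred flask, solid substrate dissolves to starting material, and free enzyme turns that into product. You must say what stands at 8.0 d and what a late remedy brings.

| flask | solid substrate | free enzyme | temperature | remark | time |
|---|---|---|---|---|---|
| gamma | 10 mM | 5 µM | 20 °C | the very flask that is asked about, followed so far |  |
| flask | 10 mM | 5.0 µM | 20 °C |  | 8.0 d |

- gamma (time / h: product / %): 15.0: 7.7; 30.0: 13.2; 50.0: 18.5; 72.0: 19.6; 96.0: 21.8; 120: 22.1

(each reading ± 0.5 percentage points)

- blue: change nothing and wait 4.0 d more
- amber: at 8.0 d take out 90% of the product then present, then wait 4.0 d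
- violet: at 8.0 d raise the temperature by 25 K, then wait 4.0 d
- red: at 8.0 d add free enzyme, 50.0% of the amount charged, then wait 4.0 d

- product, in percent of the solid substrate first charged, at 8.0 d
- the remedy with the largest gain of product, or "none" below 2 percentage points (blue / amber / violet / red / none)
- product present, with what was taken out counted in, in percent of the solid substrate first charged, after blue
- product present, with what was taken out counted in, in percent of the solid substrate first charged, after amber

- a species is counted by the solid substrate in it: one spent catalyst A counts as two
- given per volume of solution although it is solid: solid substrate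
- product that was removed still counts
- the numbers in the tables scatter by 0.5 percentage points (one standard deviation)
- steps that have been proposed: free enzyme -> unfolded enzyme; starting material + free enzyme <-> complex; complex -> free enzyme + product; 2 complex -> spent catalyst A; starting material + free enzyme -> spent catalyst B; solid substrate <-> starting material
- at the start none of the solid substrate is in solution
- additions bring no volume worth counting
- the earlier runs do not show what temperature does; that part of a forecast is a guess

Has the substrate run out? No. The last reading of this flask, at 120 h, shows 22.1% product, so 77.9% of the charge is not product, and the proposed steps take no product back.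

Is more coming? The last two readings differ by 0.3 percentage points, less than the scatter of 0.5 points, while the first 15.0 h brought 7.7%. So my reckoning for 8.0 d is the last reading, about 22.1%, and I expect blue and amber to stay under 2 points.

What does a charge of catalyst yield, then? The last reading of this flask gives about 442 for N, the product made per enzyme charged, the usual turnover number. Red adds 2.50 µM of free enzyme, so if late enzyme yields the same N, red promises 11 points. Put that back in: 33.1% product still leaves 66.9% of the charge as not product, and the 4.0 d of waiting equals the 96.0 h by which the readings of this flask had reached nearly all of the last one. Heating has no reading behind it, so I choose red.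

The forecast gives 23% now, red as best, 23.2% after blue and 23.2% after amber, saying “Only fresh enzyme helps”. Its figure for now lies 0.9 points above mine.

The flask gives 22.2% at 8.0 d, and red is best: blue and amber add 0.073 points each, violet 0.0098 points, and red 13 points, against the 11 points from N.

    free enzyme → unfolded enzyme (k = 0.00370 h⁻¹, Ea = 193 kJ mol⁻¹)
    starting material + free enzyme ⇌ complex (K = 310 M⁻¹, k = 8.80 × 10⁵ M⁻¹ h⁻¹, Ea = 40.0 kJ mol⁻¹, ΔH = −36.0 kJ mol⁻¹)
    complex → free enzyme + product (k = 40.0 h⁻¹, Ea = 72.0 kJ mol⁻¹)
    2 complex → spent catalyst A (k = 26000 M⁻¹ h⁻¹, Ea = 47.0 kJ mol⁻¹)
    starting material + free enzyme → spent catalyst B (k = 12.0 M⁻¹ h⁻¹, Ea = 46.0 kJ mol⁻¹)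
    solid substrate ⇌ starting material, rate k6*(cs6 - [starting material]) while solid is left; crystals form when [starting material] > cs6 (solubility = 6.60 mM, k = 0.0510 h⁻¹)
    (constants at 20 °C)

At 19.0 h, complex passes into free enzyme + product 660 times as fast as into spent catalyst A. At 192 h, the catalyst of this flask stands as 51.1% spent catalyst A, 43.7% spent catalyst B and 5.10% unfolded enzyme, with 0.109% complex and 0.0539% free enzyme. For the neighbour flask charged with 6.0 mM of solid substrate and the same 5.0 µM of free enzyme, N gives 36.8% of its charge as product; the computed neighbour flask gives 37.1%.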